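**Plan**

- Numbering: rings A and B are a 6,7,8,9-tetrahydro-5H-benzo[7]annulene (OMe on C2–C4, C5 spiro, C6H2, methyls on C7 and C8, benzoate on C9); ring C carries primes (C2′–C6′).
- Retrosynthesis: exchange the C9 benzoate for a silyl ether; cut ring C at C2′=C3′ and C6′=C5′; cut ring B at C4a–C5, then C5–C6; cut C9–C9a; cut C7–C8.
- Enabling feature: ring C (C5, C2′H, C3′OMe, C4′=O, C5′OMe, C6′H) has a mirror plane through C5 and C4′. C5 is therefore not stereogenic, C3′–C4′–C5′ with its three oxygens is 1,3-dimethoxypropan-2-one, and C2′ and C6′ are two formyl carbons on C5.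
- Forward: the C6–C9 chain is made first by joining two propionyl units at C7–C8, ring A is added at C9, a malonate at C6, ring B is closed by C4a–C5 arylation, ring C by a (3+3) double aldol condensation, and the C9 ester is set last.
- Stereochemistry: C7 and C8 come from the (R)-benzyloxazolidinone in an oxidative enolate coupling; C9 comes from Felkin–Anh addition to the C8-stereogenic aldehyde; nothing else is stereogenic.

Key step: step 14

Remark: the geminal dialdehyde is assumed to be too prone to deformylation on silica and is used crude in the key step.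

**Route**

Step 1
Reactants: 1 (R)-4-benzyl-3-propionyloxazolidin-2-one (two molecules are joined)
Product: 3 (4R,4′R)-3,3′-[(2S,3S)-2,3-dimethylbutanedioyl]bis(4-benzyl-1,3-oxazolidin-2-one), via lithium Z-enolate 2 (not isolated)
Conditions: LiN(iPr)2 (1.05 equiv), THF, −78 °C; TiCl4 (1.1 equiv), CH2Cl2, −78 °C to rt
Reagents that add atoms: (R)-4-benzyl-3-propionyloxazolidin-2-one (the second molecule of 1), CCC(=O)N1[C@H](Cc2ccccc2)COC1=O
Why: Oxidative enolate homocoupling, in which two molecules of the chelated Z-enolate are oxidised by tetravalent titanium and joined at their α-carbons (C7 and C8), each on the enolate face away from the benzyl group of the auxiliary, which should favour the C2-symmetric (2S,3S) dimer over the meso and (2R,3R) isomers.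

Step 2
Reactants: 3 (4R,4′R)-3,3′-[(2S,3S)-2,3-dimethylbutanedioyl]bis(4-benzyl-1,3-oxazolidin-2-one)
Product: 4 (2S,3S)-2,3-dimethylbutane-1,4-diol
Conditions: LiBH4, H2O, Et2O, 0 °C to rt
Reagents that add atoms: none
Why: Reductive cleavage of N-acyloxazolidinones with LiBH4 should reduce both imide carbonyls to primary alcohols without touching the α-stereocentres and release the auxiliary for recovery.

Step 3
Reactants: 4 (2S,3S)-2,3-dimethylbutane-1,4-diol
Product: 5 (2S,3S)-4-[(tert-butyldimethylsilyl)oxy]-2,3-dimethylbutan-1-ol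
Conditions: NaH (1 equiv), THF, rt; TBSCl (1 equiv), 0 °C to rt
Reagents that add atoms: tert-butyldimethylsilyl chloride, CC(C)(C)[Si](C)(C)Cl
Why: Monosilylation of a symmetric diol through its sparingly soluble monosodium alkoxide should stop after one silylation, and because the diol is C2-symmetric only one mono-ether can form.

Step 4
Reactants: 5 (2S,3S)-4-[(tert-butyldimethylsilyl)oxy]-2,3-dimethylbutan-1-ol
Product: 6 (2S,3S)-4-[(tert-butyldimethylsilyl)oxy]-2,3-dimethylbutanal
Conditions: TEMPO (cat.), PhI(OAc)2, CH2Cl2, rt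
Reagents that add atoms: none
Why: The non-basic oxoammonium oxidation stops at the aldehyde and should leave the epimerisable α-methyl centre (C8) intact, the aldehyde being used at once.

Step 5
Reactants: 6 (2S,3S)-4-[(tert-butyldimethylsilyl)oxy]-2,3-dimethylbutanal, 7 5-bromo-1,2,3-trimethoxybenzene
Product: 9 (1R,2S,3S)-4-[(tert-butyldimethylsilyl)oxy]-2,3-dimethyl-1-(3,4,5-trimethoxyphenyl)butan-1-ol, via (3,4,5-trimethoxyphenyl)lithium 8 (not isolated)
Conditions: 7, n-BuLi, THF, −78 °C; then 6, −78 °C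
Reagents that add atoms: none
Why: Bromine–lithium exchange followed by 1,2-addition to the α-stereogenic aldehyde should follow the Felkin–Anh model (C7 branch anti to the incoming aryl group, attack past the C8 hydrogen) and give the 8,9-syn alcohol with C9 R, the minor C9 epimer being removed by chromatography.

Step 6
Reactants: 9 (1R,2S,3S)-4-[(tert-butyldimethylsilyl)oxy]-2,3-dimethyl-1-(3,4,5-trimethoxyphenyl)butan-1-ol
Product: 10 (1R,2S,3S)-1,4-bis[(tert-butyldimethylsilyl)oxy]-2,3-dimethyl-1-(3,4,5-trimethoxyphenyl)butane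
Conditions: TBSOTf, 2,6-lutidine, CH2Cl2, −78 to 0 °C
Reagents that add atoms: tert-butyldimethylsilyl trifluoromethanesulfonate, CC(C)(C)[Si](C)(C)OS(=O)(=O)C(F)(F)F
Why: Silyl triflate with a hindered pyridine base is the standard silylation of a hindered secondary benzylic alcohol and proceeds at oxygen with retention at C9.

Step 7
Reactants: 10 (1R,2S,3S)-1,4-bis[(tert-butyldimethylsilyl)oxy]-2,3-dimethyl-1-(3,4,5-trimethoxyphenyl)butane
Product: 11 (1R,2S,3S)-1-(2-bromo-3,4,5-trimethoxyphenyl)-1,4-bis[(tert-butyldimethylsilyl)oxy]-2,3-dimethylbutane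
Conditions: NBS, MeCN, 0 °C to rt
Reagents that add atoms: N-bromosuccinimide, O=C1CCC(=O)N1Br
Why: Electrophilic aromatic bromination can only occur at the two equivalent free positions, each ortho to one methoxy group and para to another, so a single monobromide (the future C4a) should form and the second bromination is slowed by the first.

Step 8
Reactants: 11 (1R,2S,3S)-1-(2-bromo-3,4,5-trimethoxyphenyl)-1,4-bis[(tert-butyldimethylsilyl)oxy]-2,3-dimethylbutane
Product: 12 (2S,3S,4R)-4-(2-bromo-3,4,5-trimethoxyphenyl)-4-[(tert-butyldimethylsilyl)oxy]-2,3-dimethylbutan-1-ol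
Conditions: HF·pyridine, pyridine, THF, 0 °C
Reagents that add atoms: none
Why: Buffered fluoride desilylation is governed by steric access, so the primary silyl ether should cleave well before the secondary benzylic one, which is flanked by the brominated ring and the C8 methyl group.

Step 9
Reactants: 12 (2S,3S,4R)-4-(2-bromo-3,4,5-trimethoxyphenyl)-4-[(tert-butyldimethylsilyl)oxy]-2,3-dimethylbutan-1-ol
Product: 13 (1R,2S,3S)-1-(2-bromo-3,4,5-trimethoxyphenyl)-1-[(tert-butyldimethylsilyl)oxy]-4-iodo-2,3-dimethylbutane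
Conditions: I2, PPh3, imidazole, CH2Cl2, 0 °C to rt
Reagents that add atoms: iodine, II
Why: Appel-type iodination converts the primary alcohol through its alkoxyphosphonium salt into the iodide by SN2 at C6, a non-stereogenic carbon, under near-neutral conditions that spare the silyl ether.

Step 10
Reactants: 13 (1R,2S,3S)-1-(2-bromo-3,4,5-trimethoxyphenyl)-1-[(tert-butyldimethylsilyl)oxy]-4-iodo-2,3-dimethylbutane, 14 dimethyl malonate
Product: 16 dimethyl 2-[(2R,3S,4R)-4-(2-bromo-3,4,5-trimethoxyphenyl)-4-[(tert-butyldimethylsilyl)oxy]-2,3-dimethylbutyl]malonate, via sodium dimethyl malonate 15 (not isolated)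
Conditions: 14 (3 equiv), NaH, THF/DMF, 0 °C; then 13, 60 °C
Reagents that add atoms: none
Why: Malonic ester alkylation of the primary iodide by SN2 forms the C5–C6 bond, excess malonate suppressing dialkylation and the aryl bromide being inert to the soft enolate without a catalyst.

Step 11
Reactants: 16 dimethyl 2-[(2R,3S,4R)-4-(2-bromo-3,4,5-trimethoxyphenyl)-4-[(tert-butyldimethylsilyl)oxy]-2,3-dimethylbutyl]malonate
Product: 17 dimethyl (7R,8S,9R)-9-[(tert-butyldimethylsilyl)oxy]-2,3,4-trimethoxy-7,8-dimethyl-6,7,8,9-tetrahydro-5H-benzo[7]annulene-5,5-dicarboxylate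
Conditions: Pd(OAc)2 (cat.), P(t-Bu)3·HBF4, Cs2CO3, toluene, 100 °C
Reagents that add atoms: none
Why: Intramolecular palladium-catalysed α-arylation of a malonate, in which zerovalent palladium carrying the bulky electron-rich phosphine inserts into the hindered C–Br bond, the enolate displaces bromide and reductive elimination forms C4a–C5 and the quaternary centre, closing the seven-membered ring B with the help of the ortho tether and the substituted chain.

Step 12
Reactants: 17 dimethyl (7R,8S,9R)-9-[(tert-butyldimethylsilyl)oxy]-2,3,4-trimethoxy-7,8-dimethyl-6,7,8,9-tetrahydro-5H-benzo[7]annulene-5,5-dicarboxylate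
Product: 18 [(7R,8S,9R)-9-[(tert-butyldimethylsilyl)oxy]-2,3,4-trimethoxy-7,8-dimethyl-6,7,8,9-tetrahydro-5H-benzo[7]annulene-5,5-diyl]dimethanol
Conditions: LiAlH4, THF, 0 °C to rt
Reagents that add atoms: none
Why: LiAlH4 reduction of a 2,2-disubstituted malonate to the 1,3-diol is standard, and the silyl ether, the aryl ethers and the three stereocentres are not affected.

Step 13
Reactants: 18 [(7R,8S,9R)-9-[(tert-butyldimethylsilyl)oxy]-2,3,4-trimethoxy-7,8-dimethyl-6,7,8,9-tetrahydro-5H-benzo[7]annulene-5,5-diyl]dimethanol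
Product: 19 (7R,8S,9R)-9-[(tert-butyldimethylsilyl)oxy]-2,3,4-trimethoxy-7,8-dimethyl-6,7,8,9-tetrahydro-5H-benzo[7]annulene-5,5-dicarbaldehyde
Conditions: (COCl)2, DMSO, CH2Cl2, −78 °C; Et3N, −78 to 0 °C
Reagents that add atoms: none
Why: Twofold Swern oxidation activates both neopentyl-type alcohols at low temperature before base is added and should give the non-enolisable 2,2-disubstituted malondialdehyde without over-oxidation, the product being taken on crude.

Step 14
Reactants: 19 (7R,8S,9R)-9-[(tert-butyldimethylsilyl)oxy]-2,3,4-trimethoxy-7,8-dimethyl-6,7,8,9-tetrahydro-5H-benzo[7]annulene-5,5-dicarbaldehyde, 20 1,3-dimethoxypropan-2-one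
Product: 22 (7R,8S,9R)-9-[(tert-butyldimethylsilyl)oxy]-2,3,4,3′,5′-pentamethoxy-7,8-dimethyl-6,7,8,9-tetrahydrospiro[benzo[7]annulene-5,1′-cyclohexa[2,5]dien]-4′-one, via cyclic bis-aldol diol 21 (not isolated)
Conditions: 20 (3 equiv), pyrrolidine (0.3 equiv), AcOH (0.6 equiv), 4 Å MS, toluene, rt then 70 °C
Reagents that add atoms: none
Why: Proposed new method: pyrrolidinium acetate should convert 20 into its enamine, which adds to one formyl group of 19; the iminium so formed tautomerises to the α′-enamine, whose carbon attacks the second formyl group in a 6-(enolendo)-exo-trig aldol, so ring C closes at the stage of diol 21 and no alkene geometry has to be correct. Warming should then drive two iminium-assisted E1cB dehydrations to the cross-conjugated dienone, which cannot enolise or aromatise because C5 is quaternary and is therefore the thermodynamic sink. The closest known reaction types are the condensation of malondialdehyde derivatives with acetone derivatives to give para-substituted phenols and the enamine aldol addition of protected dihydroxyacetones to α-branched aldehydes; a 2,2-disubstituted malondialdehyde has not been used in this way. No stereocentre is created, because the four transient centres of 21 are erased and the mirror plane through C5 and C4′ makes both formyl groups lead to the same product. The selectivity needed is chemoselectivity, aldol addition faster than amine-induced deformylation of the 1,3-dialdehyde. It should be secured by the low concentration of free amine in the buffered salt, by the excess of ketone, and by the fact that after the first addition the substrate is no longer a 1,3-dicarbonyl compound and the second aldol is intramolecular.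

Step 15
Reactants: 22 (7R,8S,9R)-9-[(tert-butyldimethylsilyl)oxy]-2,3,4,3′,5′-pentamethoxy-7,8-dimethyl-6,7,8,9-tetrahydrospiro[benzo[7]annulene-5,1′-cyclohexa[2,5]dien]-4′-one
Product: 23 (7R,8S,9R)-9-hydroxy-2,3,4,3′,5′-pentamethoxy-7,8-dimethyl-6,7,8,9-tetrahydrospiro[benzo[7]annulene-5,1′-cyclohexa[2,5]dien]-4′-one
Conditions: Bu4NF, AcOH, THF, 0 °C to rt
Reagents that add atoms: none
Why: Fluoride desilylation cleaves the Si–O bond without touching C9, and the acetic acid buffer should keep the freed alkoxide from adding to the dienone and avoid the acid that would ionise the benzylic position.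

Step 16
Reactants: 23 (7R,8S,9R)-9-hydroxy-2,3,4,3′,5′-pentamethoxy-7,8-dimethyl-6,7,8,9-tetrahydrospiro[benzo[7]annulene-5,1′-cyclohexa[2,5]dien]-4′-one
Product: 24 (7R,8S,9R)-2,3,4,3′,5′-pentamethoxy-7,8-dimethyl-4′-oxo-6,7,8,9-tetrahydrospiro[benzo[7]annulene-5,1′-cyclohexa[2,5]dien]-9-yl benzoate
Conditions: BzCl, Et3N, DMAP (cat.), CH2Cl2, 0 °C to rt
Reagents that add atoms: benzoyl chloride, O=C(Cl)c1ccccc1
Why: DMAP-catalysed O-acylation of the secondary benzylic alcohol forms the benzoate at oxygen with retention at C9 and leaves the non-enolisable dienone untouched.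

**Compound list**

1 | (R)-4-benzyl-3-propionyloxazolidin-2-one | CCC(=O)N1[C@H](Cc2ccccc2)COC1=O | starting material
2 | lithium (Z)-1-[(4R)-4-benzyl-2-oxo-1,3-oxazolidin-3-yl]prop-1-en-1-olate | C/C=C(\O[Li])N1[C@H](Cc2ccccc2)COC1=O | intermediate
3 | (4R,4′R)-3,3′-[(2S,3S)-2,3-dimethylbutanedioyl]bis(4-benzyl-1,3-oxazolidin-2-one) | O=C([C@@H](C)[C@H](C)C(=O)N1[C@H](Cc2ccccc2)COC1=O)N1[C@H](Cc2ccccc2)COC1=O | intermediate
4 | (2S,3S)-2,3-dimethylbutane-1,4-diol | OC[C@@H](C)[C@H](C)CO | intermediate
5 | (2S,3S)-4-[(tert-butyldimethylsilyl)oxy]-2,3-dimethylbutan-1-ol | CC(C)(C)[Si](C)(C)OC[C@@H](C)[C@H](C)CO | intermediate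
6 | (2S,3S)-4-[(tert-butyldimethylsilyl)oxy]-2,3-dimethylbutanal | CC(C)(C)[Si](C)(C)OC[C@@H](C)[C@H](C)C=O | intermediate
7 | 5-bromo-1,2,3-trimethoxybenzene | COc1cc(Br)cc(OC)c1OC | starting material
8 | (3,4,5-trimethoxyphenyl)lithium | [Li]c1cc(OC)c(OC)c(OC)c1 | intermediate
9 | (1R,2S,3S)-4-[(tert-butyldimethylsilyl)oxy]-2,3-dimethyl-1-(3,4,5-trimethoxyphenyl)butan-1-ol | CC(C)(C)[Si](C)(C)OC[C@@H](C)[C@H](C)[C@@H](O)c1cc(OC)c(OC)c(OC)c1 | intermediate
10 | (1R,2S,3S)-1,4-bis[(tert-butyldimethylsilyl)oxy]-2,3-dimethyl-1-(3,4,5-trimethoxyphenyl)butane | CC(C)(C)[Si](C)(C)OC[C@@H](C)[C@H](C)[C@@H](O[Si](C)(C)C(C)(C)C)c1cc(OC)c(OC)c(OC)c1 | intermediate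
11 | (1R,2S,3S)-1-(2-bromo-3,4,5-trimethoxyphenyl)-1,4-bis[(tert-butyldimethylsilyl)oxy]-2,3-dimethylbutane | CC(C)(C)[Si](C)(C)OC[C@@H](C)[C@H](C)[C@@H](O[Si](C)(C)C(C)(C)C)c1cc(OC)c(OC)c(OC)c1Br | intermediate
12 | (2S,3S,4R)-4-(2-bromo-3,4,5-trimethoxyphenyl)-4-[(tert-butyldimethylsilyl)oxy]-2,3-dimethylbutan-1-ol | OC[C@@H](C)[C@H](C)[C@@H](O[Si](C)(C)C(C)(C)C)c1cc(OC)c(OC)c(OC)c1Br | intermediate
13 | (1R,2S,3S)-1-(2-bromo-3,4,5-trimethoxyphenyl)-1-[(tert-butyldimethylsilyl)oxy]-4-iodo-2,3-dimethylbutane | IC[C@@H](C)[C@H](C)[C@@H](O[Si](C)(C)C(C)(C)C)c1cc(OC)c(OC)c(OC)c1Br | intermediate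
14 | dimethyl malonate | COC(=O)CC(=O)OC | starting material
15 | sodium dimethyl malonate | [Na+].COC(=O)[CH-]C(=O)OC | intermediate
16 | dimethyl 2-[(2R,3S,4R)-4-(2-bromo-3,4,5-trimethoxyphenyl)-4-[(tert-butyldimethylsilyl)oxy]-2,3-dimethylbutyl]malonate | COC(=O)C(C[C@@H](C)[C@H](C)[C@@H](O[Si](C)(C)C(C)(C)C)c1cc(OC)c(OC)c(OC)c1Br)C(=O)OC | intermediate
17 | dimethyl (7R,8S,9R)-9-[(tert-butyldimethylsilyl)oxy]-2,3,4-trimethoxy-7,8-dimethyl-6,7,8,9-tetrahydro-5H-benzo[7]annulene-5,5-dicarboxylate | COC(=O)C1(C(=O)OC)C[C@@H](C)[C@H](C)[C@@H](O[Si](C)(C)C(C)(C)C)c2cc(OC)c(OC)c(OC)c12 | intermediate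
18 | [(7R,8S,9R)-9-[(tert-butyldimethylsilyl)oxy]-2,3,4-trimethoxy-7,8-dimethyl-6,7,8,9-tetrahydro-5H-benzo[7]annulene-5,5-diyl]dimethanol | OCC1(CO)C[C@@H](C)[C@H](C)[C@@H](O[Si](C)(C)C(C)(C)C)c2cc(OC)c(OC)c(OC)c12 | intermediate
19 | (7R,8S,9R)-9-[(tert-butyldimethylsilyl)oxy]-2,3,4-trimethoxy-7,8-dimethyl-6,7,8,9-tetrahydro-5H-benzo[7]annulene-5,5-dicarbaldehyde | O=CC1(C=O)C[C@@H](C)[C@H](C)[C@@H](O[Si](C)(C)C(C)(C)C)c2cc(OC)c(OC)c(OC)c12 | intermediate
20 | 1,3-dimethoxypropan-2-one | COCC(=O)COC | starting material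
21 | (7R,8S,9R)-9-[(tert-butyldimethylsilyl)oxy]-2′,6′-dihydroxy-2,3,4,3′,5′-pentamethoxy-7,8-dimethyl-6,7,8,9-tetrahydrospiro[benzo[7]annulene-5,1′-cyclohexan]-4′-one (mixture of diastereomers at C2′, C3′, C5′ and C6′) | COC1C(O)C2(C(O)C(OC)C1=O)C[C@@H](C)[C@H](C)[C@@H](O[Si](C)(C)C(C)(C)C)c1cc(OC)c(OC)c(OC)c12 | intermediate
22 | (7R,8S,9R)-9-[(tert-butyldimethylsilyl)oxy]-2,3,4,3′,5′-pentamethoxy-7,8-dimethyl-6,7,8,9-tetrahydrospiro[benzo[7]annulene-5,1′-cyclohexa[2,5]dien]-4′-one | COC1=CC2(C=C(OC)C1=O)C[C@@H](C)[C@H](C)[C@@H](O[Si](C)(C)C(C)(C)C)c1cc(OC)c(OC)c(OC)c12 | intermediate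
23 | (7R,8S,9R)-9-hydroxy-2,3,4,3′,5′-pentamethoxy-7,8-dimethyl-6,7,8,9-tetrahydrospiro[benzo[7]annulene-5,1′-cyclohexa[2,5]dien]-4′-one | COC1=CC2(C=C(OC)C1=O)C[C@@H](C)[C@H](C)[C@@H](O)c1cc(OC)c(OC)c(OC)c12 | intermediate
24 | (7R,8S,9R)-2,3,4,3′,5′-pentamethoxy-7,8-dimethyl-4′-oxo-6,7,8,9-tetrahydrospiro[benzo[7]annulene-5,1′-cyclohexa[2,5]dien]-9-yl benzoate | COC1=CC2(C=C(OC)C1=O)C[C@@H](C)[C@H](C)[C@@H](OC(=O)c1ccccc1)c1cc(OC)c(OC)c(OC)c12 | target

**Step count**

Total steps: 16. Longest linear sequence: 16 steps, from 1 to 24; compounds 7, 14 and 20 enter as purchased.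

**Steps most likely to fail**

Step 14 (ring C). What may go wrong: the amine may remove a formyl group from the 1,3-dialdehyde before the first aldol; the acyclic mono-adduct may dehydrate early to the enone geometry that cannot cyclise; or the diol may not dehydrate fully. The fallback makes each C–C bond by a directed aldol addition and removes water in a separate operation. It sets out from 19 (with 20) and returns at 22. Compound 20 is deprotonated with LiN(iPr)2 in THF at −78 °C to lithium (Z)-1,3-dimethoxyprop-1-en-2-olate F1, and 19 is added at −78 °C. A carbon nucleophile cannot deformylate, and a cold quench should give the acyclic mono-aldol, 5-(1-hydroxy-2,4-dimethoxy-3-oxobutyl)-5-carbaldehyde F2, as a diastereomer mixture. Treatment of F2 with LiN(SiMe3)2 (2.2 equiv, THF, −78 to −40 °C) removes the hydroxyl proton and then the less hindered α′ proton, and the enolate closes onto the remaining formyl group to give 21, now isolated. MsCl/Et3N converts 21 into the 2′,6′-bis(methanesulfonate) F3, and DBU in CH2Cl2 effects both eliminations to 22.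

Step 11 (ring B). What may go wrong: oxidative addition into the doubly ortho-flanked C–Br bond may be slow, or reductive elimination to a quaternary centre in a seven-membered ring may fail, so that hydrodebromination takes over. The fallback reverses the order of the two bonds at C5: the aryl–C5 bond is made intermolecularly on unsubstituted malonate (a tertiary centre), and ring B is then closed at C5–C6 by alkylation. It sets out from 11 (with 14) and returns at 17. Compounds 11 and 14 are coupled with Pd(OAc)2/P(t-Bu)3 and K3PO4 in toluene at 70–100 °C to give the aryl malonate, dimethyl 2-{6-[(1R,2S,3S)-1,4-bis[(tert-butyldimethylsilyl)oxy]-2,3-dimethylbutyl]-2,3,4-trimethoxyphenyl}malonate F4. HF·pyridine/pyridine removes the primary silyl group to give the alcohol, dimethyl 2-{6-[(1R,2S,3S)-1-[(tert-butyldimethylsilyl)oxy]-4-hydroxy-2,3-dimethylbutyl]-2,3,4-trimethoxyphenyl}malonate F5. I2/PPh3/imidazole gives the iodide, dimethyl 2-{6-[(1R,2S,3S)-1-[(tert-butyldimethylsilyl)oxy]-4-iodo-2,3-dimethylbutyl]-2,3,4-trimethoxyphenyl}malonate F6. Cs2CO3 in DMF at high dilution then closes ring B by 7-exo-tet alkylation of the arylmalonate anion to give 17.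

Step 5 (C9). What may go wrong: facial selectivity in the addition to the α-methyl aldehyde may be poor, and the basic aryllithium may epimerise C8. The fallback replaces substrate control by catalyst control with a less basic aryl donor. It sets out from 6 and 8 (made from 7 as before) and returns at 9. Compound 8 is treated with ZnCl2 and then n-BuLi to give butyl(3,4,5-trimethoxyphenyl)zinc F7. N,N,N′,N′-tetraethylethylenediamine is added to sequester lithium chloride, together with a catalytic amount of the 3-exo-morpholinoisoborneol enantiomer that delivers the aryl group to the Si face of 6 (expected to be the levorotatory one, to be confirmed by a test with both antipodes). F7 then adds to 6 in toluene/hexane at 0 °C to give 9, with the catalyst and Felkin preferences matched.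

**Further compounds**

F1 | step 14 | lithium (Z)-1,3-dimethoxyprop-1-en-2-olate | CO/C=C(\O[Li])COC
F2 | step 14 | (7R,8S,9R)-9-[(tert-butyldimethylsilyl)oxy]-5-(1-hydroxy-2,4-dimethoxy-3-oxobutyl)-2,3,4-trimethoxy-7,8-dimethyl-6,7,8,9-tetrahydro-5H-benzo[7]annulene-5-carbaldehyde (diastereomer mixture at the new centres) | COCC(=O)C(OC)C(O)C1(C=O)C[C@@H](C)[C@H](C)[C@@H](O[Si](C)(C)C(C)(C)C)c2cc(OC)c(OC)c(OC)c12
F3 | step 14 | 2′,6′-bis(methanesulfonate) of 21 (diastereomer mixture at C2′, C3′, C5′ and C6′) | COC1C(OS(C)(=O)=O)C2(C(OS(C)(=O)=O)C(OC)C1=O)C[C@@H](C)[C@H](C)[C@@H](O[Si](C)(C)C(C)(C)C)c1cc(OC)c(OC)c(OC)c12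
F4 | step 11 | dimethyl 2-{6-[(1R,2S,3S)-1,4-bis[(tert-butyldimethylsilyl)oxy]-2,3-dimethylbutyl]-2,3,4-trimethoxyphenyl}malonate | CC(C)(C)[Si](C)(C)OC[C@@H](C)[C@H](C)[C@@H](O[Si](C)(C)C(C)(C)C)c1cc(OC)c(OC)c(OC)c1C(C(=O)OC)C(=O)OC
F5 | step 11 | dimethyl 2-{6-[(1R,2S,3S)-1-[(tert-butyldimethylsilyl)oxy]-4-hydroxy-2,3-dimethylbutyl]-2,3,4-trimethoxyphenyl}malonate | OC[C@@H](C)[C@H](C)[C@@H](O[Si](C)(C)C(C)(C)C)c1cc(OC)c(OC)c(OC)c1C(C(=O)OC)C(=O)OC
F6 | step 11 | dimethyl 2-{6-[(1R,2S,3S)-1-[(tert-butyldimethylsilyl)oxy]-4-iodo-2,3-dimethylbutyl]-2,3,4-trimethoxyphenyl}malonate | IC[C@@H](C)[C@H](C)[C@@H](O[Si](C)(C)C(C)(C)C)c1cc(OC)c(OC)c(OC)c1C(C(=O)OC)C(=O)OC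
F7 | step 5 | butyl(3,4,5-trimethoxyphenyl)zinc | CCCC[Zn]c1cc(OC)c(OC)c(OC)c1
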